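## Retrosynthetic overview

1. Triene: the C2''–C3'' bond is cut to give a 4-ethynyl epoxyquinol and a bromodienamide of the bought aminocyclopentenone (hydrostannation/Stille); the cyclopentenone ring is bought.
2. Oxirane (second and last ring formed): a trans-5,6-diol is closed by SN2 of the C5 oxygen on a C6 mesylate, which puts the epoxide anti to the C4 hydroxyl; C5 and C6 come from L-tartaric acid.
3. Key C2–N enamide bond: blue-light, copper-catalysed coupling of a 2-iodocyclohexenone with the chiral primary amide, whose stereocentre comes from (S)-3-bromo-2-methylpropan-1-ol.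
4. Cyclohexenone (first ring formed): ring-closing metathesis of a vinyl ketone/vinyl carbinol; the C4 carbinol is set by chelation-controlled vinyl Grignard addition to a tartrate-derived ynone.
5. Ring order: cyclohexenone (metathesis), then oxirane (SN2 closure); the tartrate dioxolane is carried as a temporary ring.

Assumption: 1, 6, 9 (as its hydrochloride) and 12 are bought as such, and every reagent named on a Conditions line is commercial.

## Route

Step 1
Reactants: 1 (S)-3-bromo-2-methylpropan-1-ol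
Product: 2 (R)-2-methylhexan-1-ol
Conditions: n-PrMgCl (3 equiv), Li2CuCl4 (3 mol%), THF, −78 °C to 0 °C; aq NH4Cl
Reagents that add atoms: n-propylmagnesium chloride, CCC[Mg]Cl
Why: Copper-catalysed Kochi-type sp3–sp3 Grignard cross-coupling at the primary bromide of the magnesium alkoxide; the stereocentre is not touched and only its CIP label changes from S to R.

Step 2
Reactants: 2 (R)-2-methylhexan-1-ol
Product: 4 ethyl (2E,4R)-2,4-dimethyloct-2-enoate, via (R)-2-methylhexanal 3 (not isolated)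
Conditions: TEMPO (10 mol%), PhI(OAc)2 (1.1 equiv), CH2Cl2, 20 °C; then Ph3P=C(Me)CO2Et (1.4 equiv), 20 to 40 °C
Reagents that add atoms: ethyl 2-(triphenylphosphoranylidene)propanoate, CCOC(=O)C(C)=P(c1ccccc1)(c1ccccc1)c1ccccc1
Why: Non-basic TEMPO oxidation gives the α-chiral aldehyde without racemisation and the stabilised ylide traps it in the same flask in an E-selective Wittig reaction.

Step 3
Reactants: 4 ethyl (2E,4R)-2,4-dimethyloct-2-enoate
Product: 5 (2E,4R)-2,4-dimethyloct-2-enamide
Conditions: AlMe3 (3 equiv), NH4Cl (3 equiv), toluene, 0 to 50 °C; aq HCl work-up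
Reagents that add atoms: ammonium chloride, [NH4+].[Cl-]
Why: Weinreb aluminium-amide aminolysis converts the hindered enoate directly into the primary amide without touching the alkene geometry or the allylic stereocentre.

Step 4
Reactants: 6 glutaconaldehyde potassium salt
Product: 7 (2E,4E)-5-bromopenta-2,4-dienal
Conditions: PPh3, Br2, CH2Cl2, 0 °C; then 6, 0 to 20 °C
Reagents that add atoms: bromine, BrBr
Why: Appel-type deoxybromination of the vinylogous formate enolate by Ph3PBr2 (O-phosphonium formation, then addition–elimination by bromide) gives the thermodynamically favoured all-trans bromodienal.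

Step 5
Reactants: 7 (2E,4E)-5-bromopenta-2,4-dienal
Product: 8 (2E,4E)-5-bromopenta-2,4-dienoic acid
Conditions: NaClO2, NaH2PO4, 2-methyl-2-butene, t-BuOH–H2O, 0 °C
Reagents that add atoms: sodium chlorite, [Na+].[O-]Cl=O
Why: Pinnick oxidation converts the enal into the acid without isomerising or halogenating the bromodiene, the hypochlorite being scavenged by 2-methyl-2-butene.

Step 6
Reactants: 8 (2E,4E)-5-bromopenta-2,4-dienoic acid; 9 2-amino-3-hydroxycyclopent-2-en-1-one hydrochloride
Product: 11 (2E,4E)-5-bromo-N-(2-hydroxy-5-oxocyclopent-1-en-1-yl)penta-2,4-dienamide, via bromodienoyl chloride 10 (not isolated)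
Conditions: (COCl)2, DMF (cat.), CH2Cl2, 0 °C; evaporate; then 9, pyridine, CH2Cl2, −20 to 20 °C, dark
Reagents that add atoms: none
Why: Acid chloride formation followed by N-acylation of the aminoenol gives the amide, the N-acyl compound being the stable acylation product of this vinylogous acid.

Step 7
Reactants: 12 dimethyl (4R,5R)-2,2-dimethyl-1,3-dioxolane-4,5-dicarboxylate
Product: 13 (4R,5R)-N4,N5-dimethoxy-N4,N5,2,2-tetramethyl-1,3-dioxolane-4,5-dicarboxamide
Conditions: MeNHOMe·HCl (5 equiv), i-PrMgCl (10 equiv), THF, −20 to 0 °C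
Reagents that add atoms: N,O-dimethylhydroxylamine hydrochloride, Cl.CNOC
Why: Aminolysis of both esters by the magnesium amide gives the bis-Weinreb amide; the trans-dioxolane stereocentres are the thermodynamic arrangement and do not epimerise.

Step 8
Reactants: 13 (4R,5R)-N4,N5-dimethoxy-N4,N5,2,2-tetramethyl-1,3-dioxolane-4,5-dicarboxamide
Product: 14 (4R,5R)-N-methoxy-N,2,2-trimethyl-5-[3-(trimethylsilyl)prop-2-ynoyl]-1,3-dioxolane-4-carboxamide
Conditions: Me3SiC≡CH, n-BuLi, THF, −78 °C; acetylide (1.0 equiv) added to 13, −78 °C; quench into cold 1 M HCl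
Reagents that add atoms: ethynyltrimethylsilane, C#C[Si](C)(C)C
Why: Weinreb ketone synthesis with one equivalent of acetylide stops at the mono-ynone because the chelated tetrahedral intermediate survives until the acidic quench, and C2 symmetry makes the two amides equivalent.

Step 9
Reactants: 14 (4R,5R)-N-methoxy-N,2,2-trimethyl-5-[3-(trimethylsilyl)prop-2-ynoyl]-1,3-dioxolane-4-carboxamide
Product: 15 1-{(4R,5R)-5-[(3S)-3-hydroxy-5-(trimethylsilyl)pent-1-en-4-yn-3-yl]-2,2-dimethyl-1,3-dioxolan-4-yl}prop-2-en-1-one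
Conditions: MgBr2·OEt2 (1.5 equiv), CH2Cl2, −78 °C; CH2=CHMgBr (3 equiv), −78 to −10 °C; inverse quench into cold 1 M HCl
Reagents that add atoms: vinylmagnesium bromide, C=C[Mg]Br
Why: Cram-chelate-controlled Grignard 1,2-addition: magnesium bridges the ynone oxygen and the adjacent dioxolane oxygen, so vinyl enters from the face of the C–H bond and sets the carbinol centre S; the second equivalent makes the vinyl ketone by Weinreb ketone synthesis.

Step 10
Reactants: 15 1-{(4R,5R)-5-[(3S)-3-hydroxy-5-(trimethylsilyl)pent-1-en-4-yn-3-yl]-2,2-dimethyl-1,3-dioxolan-4-yl}prop-2-en-1-one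
Product: 16 (4S,5R,6R)-4-hydroxy-5,6-(isopropylidenedioxy)-4-[(trimethylsilyl)ethynyl]cyclohex-2-en-1-one
Conditions: second-generation Hoveyda–Grubbs catalyst RuCl2(H2IMes)(=CH-C6H4-2-O-i-Pr) (5 mol%), CH2Cl2 (5 mM), 40 °C
Reagents that add atoms: none
Why: Ring-closing metathesis of the two terminal alkenes closes the six-membered enone; the hindered silyl alkyne is geminal to one alkene and does not take part.

Step 11
Reactants: 16 (4S,5R,6R)-4-hydroxy-5,6-(isopropylidenedioxy)-4-[(trimethylsilyl)ethynyl]cyclohex-2-en-1-one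
Product: 17 (4S,5R,6R)-4-hydroxy-2-iodo-5,6-(isopropylidenedioxy)-4-[(trimethylsilyl)ethynyl]cyclohex-2-en-1-one
Conditions: I2 (2 equiv), pyridine–CH2Cl2 (1:1), DMAP (0.2 equiv), 0 to 20 °C
Reagents that add atoms: iodine, II
Why: Johnson α-iodination (conjugate addition of the pyridine base, iodination of the enolate, E1cB loss of the base) puts iodine on C2 only and leaves the stereocentres untouched.

Step 12
Reactants: 17 (4S,5R,6R)-4-hydroxy-2-iodo-5,6-(isopropylidenedioxy)-4-[(trimethylsilyl)ethynyl]cyclohex-2-en-1-one; 5 (2E,4R)-2,4-dimethyloct-2-enamide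
Product: 18 (4S,5R,6R)-2-{[(2E,4R)-2,4-dimethyloct-2-enoyl]amino}-4-hydroxy-5,6-(isopropylidenedioxy)-4-[(trimethylsilyl)ethynyl]cyclohex-2-en-1-one
Conditions: 5 (1.3 equiv), CuI (10 mol%), 2,9-dimethyl-1,10-phenanthroline (12 mol%), K3PO4 (2 equiv), MeCN, 440 nm LEDs, 20 °C, argon
Reagents that add atoms: none
Why: Proposed new method: photoinduced copper-catalysed Goldberg N-alkenylation of a primary amide with a 2-iodoenone at 20 °C — the (2,9-dimethylphenanthroline)copper amidate formed with K3PO4 absorbs at 440 nm, its excited state passes one electron to the weak, enone-activated C(sp2)–I bond, the α-keto vinyl radical recombines in the solvent cage with the divalent copper amidate, and C–N reductive elimination from trivalent copper returns monovalent copper; the closest known reactions are the photoinduced copper-catalysed Ullmann/Goldberg couplings of amides with alkyl and aryl halides and the thermal CuI/diamine amidation of 2-iodoenones; the room-temperature, weak-base variant is chosen to spare the C–SiMe3 bond (a freed alkyne would undergo Castro–Stephens coupling) and the base-sensitive oxygenated enone, and no stereocentre is formed.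

Step 13
Reactants: 18 (4S,5R,6R)-2-{[(2E,4R)-2,4-dimethyloct-2-enoyl]amino}-4-hydroxy-5,6-(isopropylidenedioxy)-4-[(trimethylsilyl)ethynyl]cyclohex-2-en-1-one
Product: 20 (4S,5R,6R)-2-{[(2E,4R)-2,4-dimethyloct-2-enoyl]amino}-4-ethynyl-4,5,6-trihydroxycyclohex-2-en-1-one, via desilylated acetonide 19 (not isolated)
Conditions: K2CO3 (0.2 equiv), MeOH, 0 °C; then 1 M aq HCl to pH 1, 30 °C
Reagents that add atoms: none
Why: Carbonate-catalysed methanolysis of the alkynyl C–Si bond is run while the trans-fused dioxolane still holds the C5–O bond in the enolate plane (no E1cB), and acid hydrolysis of the strained trans-acetonide then frees the diol without touching any stereocentre.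

Step 14
Reactants: 20 (4S,5R,6R)-2-{[(2E,4R)-2,4-dimethyloct-2-enoyl]amino}-4-ethynyl-4,5,6-trihydroxycyclohex-2-en-1-one
Product: 22 (4S,5R,6S)-2-{[(2E,4R)-2,4-dimethyloct-2-enoyl]amino}-5,6-epoxy-4-ethynyl-4-hydroxycyclohex-2-en-1-one, via C6 mesylate 21 (not isolated)
Conditions: MsCl (1.05 equiv), 2,4,6-collidine, CH2Cl2, −30 °C; then DBU (1.2 equiv), −40 to −20 °C, 20 min; AcOH quench
Reagents that add atoms: none
Why: Selective sulfonylation of the unhindered, more acidic α-ketol hydroxyl at C6 (C5–OH is neopentyl-like, C4–OH tertiary) is followed by intramolecular Williamson (Darzens-type) SN2 closure by the C5 oxygen with inversion at C6, so the oxirane oxygen lies on the face of the retained C5–O bond, cis to the ethynyl group and anti to the C4 hydroxyl.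

Step 15
Reactants: 22 (4S,5R,6S)-2-{[(2E,4R)-2,4-dimethyloct-2-enoyl]amino}-5,6-epoxy-4-ethynyl-4-hydroxycyclohex-2-en-1-one; 11 (2E,4E)-5-bromo-N-(2-hydroxy-5-oxocyclopent-1-en-1-yl)penta-2,4-dienamide
Product: 24 (2E,4R)-N-[(1S,5R,6R)-5-hydroxy-5-[(1E,3E,5E)-7-[(2-hydroxy-5-oxocyclopent-1-en-1-yl)amino]-7-oxohepta-1,3,5-trien-1-yl]-2-oxo-7-oxabicyclo[4.1.0]hept-3-en-3-yl]-2,4-dimethyloct-2-enamide (CNP0259711.3), via (E)-vinylstannane 23 (not isolated)
Conditions: Bu3SnH (1.05 equiv), PdCl2(PPh3)2 (3 mol%), THF, 0 °C; then 11 (1.2 equiv), Pd2(dba)3 (5 mol%), AsPh3 (20 mol%), DMF, 20 °C, dark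
Reagents that add atoms: none
Why: Palladium-catalysed syn-hydrostannation of the terminal alkyne places tin on the distal carbon of the tertiary propargylic alcohol, and Stille coupling of the resulting (E)-vinylstannane with the (E,E)-bromodiene proceeds with retention at both partners to give the all-E triene under neutral conditions.

## Compound list

1 | (S)-3-bromo-2-methylpropan-1-ol | BrC[C@@H](C)CO | starting material
2 | (R)-2-methylhexan-1-ol | CCCC[C@@H](C)CO | intermediate
3 | (R)-2-methylhexanal | CCCC[C@@H](C)C=O | intermediate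
4 | ethyl (2E,4R)-2,4-dimethyloct-2-enoate | CCCC[C@@H](C)/C=C(\C)C(=O)OCC | intermediate
5 | (2E,4R)-2,4-dimethyloct-2-enamide | CCCC[C@@H](C)/C=C(\C)C(N)=O | intermediate
6 | glutaconaldehyde potassium salt | [K+].[O-]/C=C/C=C/C=O | starting material
7 | (2E,4E)-5-bromopenta-2,4-dienal | Br/C=C/C=C/C=O | intermediate
8 | (2E,4E)-5-bromopenta-2,4-dienoic acid | Br/C=C/C=C/C(=O)O | intermediate
9 | 2-amino-3-hydroxycyclopent-2-en-1-one hydrochloride | Cl.NC1=C(O)CCC1=O | starting material
10 | (2E,4E)-5-bromopenta-2,4-dienoyl chloride | Br/C=C/C=C/C(Cl)=O | intermediate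
11 | (2E,4E)-5-bromo-N-(2-hydroxy-5-oxocyclopent-1-en-1-yl)penta-2,4-dienamide | Br/C=C/C=C/C(=O)NC1=C(O)CCC1=O | intermediate
12 | dimethyl (4R,5R)-2,2-dimethyl-1,3-dioxolane-4,5-dicarboxylate (dimethyl 2,3-O-isopropylidene-L-tartrate) | COC(=O)[C@@H]1OC(C)(C)O[C@H]1C(=O)OC | starting material
13 | (4R,5R)-N4,N5-dimethoxy-N4,N5,2,2-tetramethyl-1,3-dioxolane-4,5-dicarboxamide | CON(C)C(=O)[C@@H]1OC(C)(C)O[C@H]1C(=O)N(C)OC | intermediate
14 | (4R,5R)-N-methoxy-N,2,2-trimethyl-5-[3-(trimethylsilyl)prop-2-ynoyl]-1,3-dioxolane-4-carboxamide | CON(C)C(=O)[C@@H]1OC(C)(C)O[C@H]1C(=O)C#C[Si](C)(C)C | intermediate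
15 | 1-{(4R,5R)-5-[(3S)-3-hydroxy-5-(trimethylsilyl)pent-1-en-4-yn-3-yl]-2,2-dimethyl-1,3-dioxolan-4-yl}prop-2-en-1-one | C=CC(=O)[C@@H]1OC(C)(C)O[C@H]1[C@](O)(C=C)C#C[Si](C)(C)C | intermediate
16 | (4S,5R,6R)-4-hydroxy-5,6-(isopropylidenedioxy)-4-[(trimethylsilyl)ethynyl]cyclohex-2-en-1-one (trans-fused acetonide) | O=C1C=C[C@](O)(C#C[Si](C)(C)C)[C@@H]2OC(C)(C)O[C@@H]12 | intermediate
17 | (4S,5R,6R)-4-hydroxy-2-iodo-5,6-(isopropylidenedioxy)-4-[(trimethylsilyl)ethynyl]cyclohex-2-en-1-one | O=C1C(I)=C[C@](O)(C#C[Si](C)(C)C)[C@@H]2OC(C)(C)O[C@@H]12 | intermediate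
18 | (4S,5R,6R)-2-{[(2E,4R)-2,4-dimethyloct-2-enoyl]amino}-4-hydroxy-5,6-(isopropylidenedioxy)-4-[(trimethylsilyl)ethynyl]cyclohex-2-en-1-one | CCCC[C@@H](C)/C=C(\C)C(=O)NC1=C[C@](O)(C#C[Si](C)(C)C)[C@@H]2OC(C)(C)O[C@H]2C1=O | intermediate
19 | (4S,5R,6R)-2-{[(2E,4R)-2,4-dimethyloct-2-enoyl]amino}-4-ethynyl-4-hydroxy-5,6-(isopropylidenedioxy)cyclohex-2-en-1-one | CCCC[C@@H](C)/C=C(\C)C(=O)NC1=C[C@](O)(C#C)[C@@H]2OC(C)(C)O[C@H]2C1=O | intermediate
20 | (4S,5R,6R)-2-{[(2E,4R)-2,4-dimethyloct-2-enoyl]amino}-4-ethynyl-4,5,6-trihydroxycyclohex-2-en-1-one | CCCC[C@@H](C)/C=C(\C)C(=O)NC1=C[C@](O)(C#C)[C@H](O)[C@@H](O)C1=O | intermediate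
21 | 6-O-methanesulfonate of 20, (4S,5R,6R) | CCCC[C@@H](C)/C=C(\C)C(=O)NC1=C[C@](O)(C#C)[C@H](O)[C@@H](OS(C)(=O)=O)C1=O | intermediate
22 | (4S,5R,6S)-2-{[(2E,4R)-2,4-dimethyloct-2-enoyl]amino}-5,6-epoxy-4-ethynyl-4-hydroxycyclohex-2-en-1-one (oxirane oxygen cis to ethynyl, trans to OH) | CCCC[C@@H](C)/C=C(\C)C(=O)NC1=C[C@](O)(C#C)[C@@H]2O[C@@H]2C1=O | intermediate
23 | (4S,5R,6S)-2-{[(2E,4R)-2,4-dimethyloct-2-enoyl]amino}-5,6-epoxy-4-hydroxy-4-[(E)-2-(tributylstannyl)ethenyl]cyclohex-2-en-1-one | CCCC[C@@H](C)/C=C(\C)C(=O)NC1=C[C@](O)(/C=C/[Sn](CCCC)(CCCC)CCCC)[C@@H]2O[C@@H]2C1=O | intermediate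
24 | CNP0259711.3, (2E,4R)-N-[(1S,5R,6R)-5-hydroxy-5-[(1E,3E,5E)-7-[(2-hydroxy-5-oxocyclopent-1-en-1-yl)amino]-7-oxohepta-1,3,5-trien-1-yl]-2-oxo-7-oxabicyclo[4.1.0]hept-3-en-3-yl]-2,4-dimethyloct-2-enamide | CCCC[C@@H](C)/C=C(\C)C(=O)NC1=C[C@](O)(/C=C/C=C/C=C/C(=O)NC2=C(O)CCC2=O)[C@@H]2O[C@@H]2C1=O | target

## Step count and risks

Total step count: 15. Longest linear sequence: 9 steps (12 to 24, steps 7–15).

Steps most likely to fail:

Step 9. The C4 configuration depends on magnesium chelating a dioxolane oxygen; if open Felkin–Anh attack or 1,4-addition to the ynone competes, the C4 epimer or adducts form. The fallback reverses the order in which the two C4 substituents arrive and uses the opposite control element. It sets out from 13: one equivalent of vinylmagnesium bromide (THF, −78 °C, cold HCl quench) gives (4R,5R)-5-acryloyl-N-methoxy-N,2,2-trimethyl-1,3-dioxolane-4-carboxamide F1. Lithium (trimethylsilyl)acetylide, used in THF with CeCl3 and no chelating magnesium salt, then adds 1,2 to the vinyl ketone under Felkin–Anh control. This delivers the same carbinol configuration, (4R,5R)-5-[(3S)-3-hydroxy-5-(trimethylsilyl)pent-1-en-4-yn-3-yl]-N-methoxy-N,2,2-trimethyl-1,3-dioxolane-4-carboxamide F2. Vinylmagnesium bromide on the remaining Weinreb amide then comes back to the route at 15.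

Step 12 (the proposed new method). The vinyl radical may be reduced to the de-iodinated enone 16, or the copper amidate may not absorb strongly enough. The fallback uses known chemistry and makes the amide C(=O)–N bond last instead of the vinyl C–N bond. It sets out from 17: copper-catalysed azidation of the vinyl iodide (CuI, N,N'-dimethylethylenediamine, sodium ascorbate NaC6H7O6, NaN3, DMSO–H2O, 20 °C) gives (4S,5R,6R)-2-azido-4-hydroxy-5,6-(isopropylidenedioxy)-4-[(trimethylsilyl)ethynyl]cyclohex-2-en-1-one F3. Staudinger reduction (PPh3, THF–H2O, 0 °C) gives (4S,5R,6R)-2-amino-4-hydroxy-5,6-(isopropylidenedioxy)-4-[(trimethylsilyl)ethynyl]cyclohex-2-en-1-one F4. Separately, ester 4 is saponified (LiOH, THF–H2O) to (2E,4R)-2,4-dimethyloct-2-enoic acid F5, which is converted with (COCl)2 and catalytic DMF into (2E,4R)-2,4-dimethyloct-2-enoyl chloride F6. N-acylation of the aminoenone with this chloride in pyridine–CH2Cl2 comes back to the route at 18.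

Step 14. The wrong hydroxyl may be sulfonylated, or base may drive Payne migration of the anti hydroxy-epoxide towards the 4,5-oxirane. The fallback replaces selective O-sulfonylation by regioselective nucleophilic opening at the SN2-active α-keto carbon. It sets out from 20: trimethyl orthoacetate with catalytic pyridinium p-toluenesulfonate gives the 5,6-O-(1-methoxyethylidene) cyclic orthoacetate of 20 F7. Acetyl bromide opens the derived acetoxonium ion at C6 with inversion to give (4S,5S,6S)-5-acetoxy-6-bromo-2-{[(2E,4R)-2,4-dimethyloct-2-enoyl]amino}-4-ethynyl-4-hydroxycyclohex-2-en-1-one F8. Brief K2CO3 in MeOH at 0 °C removes the acetate and epimerises the α-bromo ketone through its enol; only the trans-bromohydrin can close, so the C5 oxygen displaces bromide and the sequence comes back to the route at 22.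

Further compounds
F1 | step 9 | (4R,5R)-5-acryloyl-N-methoxy-N,2,2-trimethyl-1,3-dioxolane-4-carboxamide | CON(C)C(=O)[C@@H]1OC(C)(C)O[C@H]1C(=O)C=C
F2 | step 9 | (4R,5R)-5-[(3S)-3-hydroxy-5-(trimethylsilyl)pent-1-en-4-yn-3-yl]-N-methoxy-N,2,2-trimethyl-1,3-dioxolane-4-carboxamide | CON(C)C(=O)[C@@H]1OC(C)(C)O[C@H]1[C@](O)(C=C)C#C[Si](C)(C)C
F3 | step 12 | (4S,5R,6R)-2-azido-4-hydroxy-5,6-(isopropylidenedioxy)-4-[(trimethylsilyl)ethynyl]cyclohex-2-en-1-one | [N-]=[N+]=NC1=C[C@](O)(C#C[Si](C)(C)C)[C@@H]2OC(C)(C)O[C@H]2C1=O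
F4 | step 12 | (4S,5R,6R)-2-amino-4-hydroxy-5,6-(isopropylidenedioxy)-4-[(trimethylsilyl)ethynyl]cyclohex-2-en-1-one | NC1=C[C@](O)(C#C[Si](C)(C)C)[C@@H]2OC(C)(C)O[C@H]2C1=O
F5 | step 12 | (2E,4R)-2,4-dimethyloct-2-enoic acid | CCCC[C@@H](C)/C=C(\C)C(=O)O
F6 | step 12 | (2E,4R)-2,4-dimethyloct-2-enoyl chloride | CCCC[C@@H](C)/C=C(\C)C(Cl)=O
F7 | step 14 | 5,6-O-(1-methoxyethylidene) cyclic orthoacetate of 20 | CCCC[C@@H](C)/C=C(\C)C(=O)NC1=C[C@](O)(C#C)[C@@H]2OC(C)(OC)O[C@H]2C1=O
F8 | step 14 | (4S,5S,6S)-5-acetoxy-6-bromo-2-{[(2E,4R)-2,4-dimethyloct-2-enoyl]amino}-4-ethynyl-4-hydroxycyclohex-2-en-1-one | CCCC[C@@H](C)/C=C(\C)C(=O)NC1=C[C@](O)(C#C)[C@H](OC(C)=O)[C@H](Br)C1=O
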